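Ring B is a hexasubstituted resorcylate (B1 CO2Me, B2 CH3, B3 O–ring A, B4 OH, B5 CH3, B6 OH). The route exploits its meta-dioxygenation with the ester ortho to B6: carbons B3–B6 are drawn from a 4-aryloxy-2-methylacetoacetate and B1–B2 from methyl 2-butynoate. A single thermal (4+2) cycloaddition of the derived 1-methoxy-1,3-bis(trimethylsilyloxy)diene makes the B2–B3 and B6–B1 bonds; methanol loss then aromatizes, delivering all six substituents and the diaryl ether at once. The diene precursor carries ring A, built from orsellinic acid, masked as allyl ester, allyl ether and dioxolane.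

Key step: step 10

Remarks on the chemistry:
- Ring A is numbered as in orsellinic acid: C1 carboxyl-bearing, C2 ether oxygen, C3 formyl, C4 hydroxyl, C5 chlorine, C6 methyl.
- "Ar" is the protected ring A group bonded through the C2 oxygen: 4-chloro-6-(1,3-dioxolan-2-yl)-3-methyl-5-(allyloxy)-2-(allyloxycarbonyl)phenyl.
- The enol ether geometries of 11, 12 and 13 are mixed and are erased on aromatization, so their SMILES carry no double-bond descriptors.
- Compounds 8, 9, 10 and 15 are racemic or epimeric at centres that are enolizable or destroyed. The target has no stereocentre.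

Step 1
Reactants: 1 orsellinic acid
Product: 2 allyl 2,4-dihydroxy-6-methylbenzoate
Conditions: allyl bromide (1.1 equiv), KHCO3 (1.2 equiv), DMF, rt
Reagents that add atoms: allyl bromide, C=CCBr
Why: Carboxylate O-alkylation (SN2); KHCO3 ionizes only the carboxylic acid, so the ester should form without touching the phenols or heating the decarboxylation-prone acid, and the allyl ester tolerates TiCl4, acid and amide base yet leaves later under neutral zerovalent-palladium catalysis.

Step 2
Reactants: 2 allyl 2,4-dihydroxy-6-methylbenzoate
Product: 3 allyl 3-formyl-2,4-dihydroxy-6-methylbenzoate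
Conditions: Cl2CHOCH3 (1.3 equiv), TiCl4 (2.5 equiv), CH2Cl2, −10 to 0 °C; then ice-cold 1 M HCl
Reagents that add atoms: dichloromethyl methyl ether, COC(Cl)Cl; water, O
Why: Rieche formylation; the titanium phenoxide/ester chelate should steer the electrophile to C3 between the two oxygens (the classical haematommate pattern of orsellinate formylation, reinforced by bond fixation in the chelated salicylate), C5 next to the methyl group being less favoured, and aqueous hydrolysis of the α-chloro ether gives the aldehyde.

Step 3
Reactants: 3 allyl 3-formyl-2,4-dihydroxy-6-methylbenzoate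
Product: 4 allyl 5-chloro-3-formyl-2,4-dihydroxy-6-methylbenzoate
Conditions: SO2Cl2 (1.05 equiv), Et2O, 0 °C, dark
Reagents that add atoms: sulfuryl chloride, O=S(=O)(Cl)Cl
Why: Electrophilic aromatic chlorination; C5 is the only unsubstituted ring carbon and is ortho to the C4 hydroxyl and para to the C2 hydroxyl, so one equivalent at low temperature should chlorinate the ring far faster than the deactivated allyl alkene.

Step 4
Reactants: 4 allyl 5-chloro-3-formyl-2,4-dihydroxy-6-methylbenzoate
Product: 5 allyl 4-(allyloxy)-5-chloro-3-formyl-2-hydroxy-6-methylbenzoate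
Conditions: allyl bromide (1.05 equiv), K2CO3 (1.1 equiv), acetone, rt
Reagents that add atoms: allyl bromide, C=CCBr
Why: Williamson etherification; the C4 hydroxyl (para to the ester, ortho to chlorine and formyl) is the more acidic phenol and should be alkylated selectively while the C2 hydroxyl stays hydrogen-bonded to the ester carbonyl, and the allyl ether survives the acid of step 5 and leaves together with the allyl ester.

Step 5
Reactants: 5 allyl 4-(allyloxy)-5-chloro-3-formyl-2-hydroxy-6-methylbenzoate
Product: 6 allyl 4-(allyloxy)-5-chloro-3-(1,3-dioxolan-2-yl)-2-hydroxy-6-methylbenzoate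
Conditions: ethylene glycol (5 equiv), TsOH·H2O (5 mol %), toluene, reflux, Dean–Stark; Et3N quench
Reagents that add atoms: ethylene glycol, OCCO
Why: Acid-catalysed acetalization with azeotropic water removal; both allyl groups are acid-stable, and masking the aldehyde at this point prevents the benzofuran-forming Rap–Stoermer condensation in step 7 and attack of amide base or enolates on the formyl group in step 9.

Step 6
Reactants: 7 methyl 2-methyl-3-oxobutanoate
Product: 9 methyl 4-bromo-2-methyl-3-oxobutanoate, via methyl 2-bromo-2-methyl-3-oxobutanoate 8 (not isolated)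
Conditions: Br2 (1.0 equiv), CHCl3, 0 °C to rt, 16 h with HBr retained; then air purge, used crude
Reagents that add atoms: bromine, BrBr
Why: Electrophilic α-bromination of a β-keto ester followed by HBr-mediated bromine migration; bromine enters first at C2 and the retained HBr relocates it to the terminal C4 position, the known behaviour of 2-alkylacetoacetates.

Step 7
Reactants: 6 allyl 4-(allyloxy)-5-chloro-3-(1,3-dioxolan-2-yl)-2-hydroxy-6-methylbenzoate; 9 methyl 4-bromo-2-methyl-3-oxobutanoate (1.3 equiv)
Product: 10 methyl 4-(Ar-oxy)-2-methyl-3-oxobutanoate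
Conditions: K2CO3 (1.2 equiv), DMF, 0 °C to rt; pH 5 buffer work-up
Reagents that add atoms: none
Why: Williamson etherification with an α-bromo ketone; the phenol is more acidic than the keto ester, so its phenoxide is formed preferentially and should displace the highly SN2-reactive bromide, as in the known preparation of 4-aryloxyacetoacetates from phenols and 4-haloacetoacetates.

Step 8
Reactants: 10 methyl 4-(Ar-oxy)-2-methyl-3-oxobutanoate
Product: 11 methyl 4-(Ar-oxy)-2-methyl-3-(trimethylsilyloxy)but-2-enoate
Conditions: Me3SiCl (1.5 equiv), Et3N (1.6 equiv), toluene, rt; filtration under argon, used crude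
Reagents that add atoms: chlorotrimethylsilane, C[Si](C)(C)Cl
Why: Soft enolization and O-silylation of a β-keto ester; the conjugated enol toward C2 is trapped, giving the 3-silyloxy-2-enoate that is the standard first stage of Chan-type bis(silyloxy)diene synthesis.

Step 9
Reactants: 11 methyl 4-(Ar-oxy)-2-methyl-3-(trimethylsilyloxy)but-2-enoate
Product: 13 4-(Ar-oxy)-1-methoxy-2-methyl-1,3-bis(trimethylsilyloxy)buta-1,3-diene, via lithium dienolate 12 (not isolated)
Conditions: LiN(iPr)2 (LDA, 1.15 equiv), THF, −78 °C, short contact; then Me3SiCl (1.3 equiv), −78 to 0 °C; hexane, filtration under argon, used crude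
Reagents that add atoms: chlorotrimethylsilane, C[Si](C)(C)Cl
Why: Kinetic γ-deprotonation of a 3-silyloxy-2-enoate and O-silylation of the dienolate (Chan–Brownbridge protocol); the OCH2 protons, activated by the enoate and the aryloxy group, should be the most acidic in the molecule, short contact at −78 °C keeps the hindered ring A ester and its ortho methyl group out of play, and the aryloxy group should settle cis to the C3 silyloxy group, on the outside of the s-cis diene.

Step 10
Reactants: 13 4-(Ar-oxy)-1-methoxy-2-methyl-1,3-bis(trimethylsilyloxy)buta-1,3-diene; 14 methyl but-2-ynoate (8 equiv, neat)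
Product: 17 methyl 5-(Ar-oxy)-2,4-dihydroxy-3,6-dimethylbenzoate, via cyclohexadiene cycloadduct 15 (not isolated), via bis(trimethylsilyl) ether 16 (not isolated)
Conditions: neat 14, sealed tube, 125 °C, 36 h; then MeOH, K2CO3 (0.2 equiv), 0 °C, 20 min; pH 7 buffer
Reagents that add atoms: none
Why: The electron-rich diene 13 adds to the electron-poor alkyne 14 in a thermal, strongly asynchronous Diels–Alder reaction (or its stepwise Mukaiyama–Michael/Claisen-type equivalent), joining the aryloxy-bearing diene terminus to the methyl-bearing alkyne carbon (B2–B3) and the ketene acetal carbon to the ester-bearing alkyne carbon (B6–B1). The closest known reaction type is the cycloaromatization of 1-alkoxy-1,3-bis(silyloxy)butadienes with alkynoates to 2,4-dihydroxybenzoates, applied here to a more crowded diene. Ring B closes as a six-membered carbocycle by intermolecular (4+2) annulation of a four-carbon and a two-carbon component, not by cyclization of a tether. The two sp3 centres of adduct 15 (B3 and B6) are transient and vanish on aromatization, so no stereocentre needs control. Regioselectivity is the selectivity required: the ketene acetal at one end makes the aryloxy-bearing carbon the nucleophilic diene terminus, which pairs with the electrophilic β carbon of the ynoate. Because B6 carries methoxy and silyloxy while B3 carries a hydrogen, aromatization expels methanol and keeps the diaryl ether, and mild methanolysis then frees both phenols while the dioxolane, allyl ether and allyl ester stay.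

Step 11
Reactants: 17 methyl 5-(Ar-oxy)-2,4-dihydroxy-3,6-dimethylbenzoate
Product: 19 5-chloro-2-[2,4-dihydroxy-5-(methoxycarbonyl)-3,6-dimethylphenoxy]-3-formyl-4-hydroxy-6-methylbenzoic acid (target), via deallylated acid 18 (not isolated)
Conditions: Pd(PPh3)4 (5 mol %), morpholine (10 equiv), THF, rt to 40 °C; then 2 M aq. HCl added to the same flask, rt
Reagents that add atoms: water, O
Why: Tsuji–Trost deallylation followed by acetal hydrolysis; zerovalent palladium ionizes the allyl ester and the allyl aryl ether to π-allyl complexes that morpholine captures, and acidification hydrolyses the oxygen-flanked aryl dioxolane at room temperature without affecting the hindered methyl ester, the aryl chloride or the diaryl ether.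

Compound list
1 | orsellinic acid (2,4-dihydroxy-6-methylbenzoic acid) | Cc1cc(O)cc(O)c1C(=O)O | starting material
2 | allyl 2,4-dihydroxy-6-methylbenzoate | Cc1cc(O)cc(O)c1C(=O)OCC=C | intermediate
3 | allyl 3-formyl-2,4-dihydroxy-6-methylbenzoate | Cc1cc(O)c(C=O)c(O)c1C(=O)OCC=C | intermediate
4 | allyl 5-chloro-3-formyl-2,4-dihydroxy-6-methylbenzoate | Cc1c(Cl)c(O)c(C=O)c(O)c1C(=O)OCC=C | intermediate
5 | allyl 4-(allyloxy)-5-chloro-3-formyl-2-hydroxy-6-methylbenzoate | Cc1c(Cl)c(OCC=C)c(C=O)c(O)c1C(=O)OCC=C | intermediate
6 | allyl 4-(allyloxy)-5-chloro-3-(1,3-dioxolan-2-yl)-2-hydroxy-6-methylbenzoate (ArOH) | Cc1c(Cl)c(OCC=C)c(C2OCCO2)c(O)c1C(=O)OCC=C | intermediate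
7 | methyl 2-methyl-3-oxobutanoate (methyl 2-methylacetoacetate) | CC(=O)C(C)C(=O)OC | starting material
8 | methyl 2-bromo-2-methyl-3-oxobutanoate (racemic, not isolated) | CC(=O)C(C)(Br)C(=O)OC | intermediate
9 | methyl 4-bromo-2-methyl-3-oxobutanoate (racemic) | BrCC(=O)C(C)C(=O)OC | intermediate
10 | methyl 4-(Ar-oxy)-2-methyl-3-oxobutanoate (racemic keto ester) | COC(=O)C(C)C(=O)COc1c(C2OCCO2)c(OCC=C)c(Cl)c(C)c1C(=O)OCC=C | intermediate
11 | methyl 4-(Ar-oxy)-2-methyl-3-(trimethylsilyloxy)but-2-enoate (E/Z mixture) | COC(=O)C(C)=C(O[Si](C)(C)C)COc1c(C2OCCO2)c(OCC=C)c(Cl)c(C)c1C(=O)OCC=C | intermediate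
12 | lithium 4-(Ar-oxy)-1-methoxy-2-methyl-3-(trimethylsilyloxy)buta-1,3-dien-1-olate (not isolated) | [Li+].[O-]C(OC)=C(C)C(O[Si](C)(C)C)=COc1c(C2OCCO2)c(OCC=C)c(Cl)c(C)c1C(=O)OCC=C | intermediate
13 | 4-(Ar-oxy)-1-methoxy-2-methyl-1,3-bis(trimethylsilyloxy)buta-1,3-diene (geometry mixed) | COC(O[Si](C)(C)C)=C(C)C(O[Si](C)(C)C)=COc1c(C2OCCO2)c(OCC=C)c(Cl)c(C)c1C(=O)OCC=C | intermediate
14 | methyl but-2-ynoate | CC#CC(=O)OC | starting material
15 | methyl 3-(Ar-oxy)-6-methoxy-2,5-dimethyl-4,6-bis(trimethylsilyloxy)cyclohexa-1,4-diene-1-carboxylate (diastereomer mixture, not isolated) | COC(=O)C1=C(C)C(Oc2c(C3OCCO3)c(OCC=C)c(Cl)c(C)c2C(=O)OCC=C)C(O[Si](C)(C)C)=C(C)C1(OC)O[Si](C)(C)C | intermediate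
16 | methyl 5-(Ar-oxy)-3,6-dimethyl-2,4-bis(trimethylsilyloxy)benzoate (not isolated) | COC(=O)c1c(C)c(Oc2c(C3OCCO3)c(OCC=C)c(Cl)c(C)c2C(=O)OCC=C)c(O[Si](C)(C)C)c(C)c1O[Si](C)(C)C | intermediate
17 | methyl 5-(Ar-oxy)-2,4-dihydroxy-3,6-dimethylbenzoate (protected diaryl ether with complete ring B) | COC(=O)c1c(C)c(Oc2c(C3OCCO3)c(OCC=C)c(Cl)c(C)c2C(=O)OCC=C)c(O)c(C)c1O | intermediate
18 | 5-chloro-2-[2,4-dihydroxy-5-(methoxycarbonyl)-3,6-dimethylphenoxy]-3-(1,3-dioxolan-2-yl)-4-hydroxy-6-methylbenzoic acid (not isolated) | COC(=O)c1c(C)c(Oc2c(C3OCCO3)c(O)c(Cl)c(C)c2C(=O)O)c(O)c(C)c1O | intermediate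
19 | 5-chloro-2-[2,4-dihydroxy-5-(methoxycarbonyl)-3,6-dimethylphenoxy]-3-formyl-4-hydroxy-6-methylbenzoic acid (CNP0210944.0) | COC(=O)c1c(C)c(Oc2c(C=O)c(O)c(Cl)c(C)c2C(=O)O)c(O)c(C)c1O | target

Total step count: 11. Longest linear sequence: 10 steps (steps 1–5 and 7–11; step 6 is a one-step side branch).

Steps most likely to fail

1. Step 10. The internal, β-methylated ynoate may add too slowly to the crowded diene. Desilylation of the diene, by adventitious acid or by the methanol the reaction itself releases, could then outrun ring formation. The fallback sets out from diene 13 and returns at 17. Diene 13 is heated at about 80 °C, neat or in toluene, with methyl buta-2,3-dienoate, a cumulated and more electrophilic two-carbon partner used in known Diels–Alder aromatizations of silyloxydienes. Addition across the conjugated allene double bond, with the same polarity matching, should give the exo-methylene cycloadduct methyl 3-(Ar-oxy)-6-methoxy-5-methyl-2-methylidene-4,6-bis(trimethylsilyloxy)cyclohex-4-ene-1-carboxylate F1. F1 loses methanol and tautomerizes, the exocyclic alkene moving into the ring, to give 16. The same K2CO3/MeOH treatment then gives 17.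

2. Step 9. The amide base may deprotonate the ring A methyl group ortho to the ester (lateral metalation), or the dienolate may close onto the ring A ester before it is silylated. The fallback sets out from keto ester 10 and returns at diene 13, bypassing 11 and 12. It is a one-flask double soft enolization with Me3SiOTf (2.3 equiv) and Et3N (2.6 equiv) in Et2O at 0 °C, the known silyl triflate route from β-keto esters to 1-alkoxy-1,3-bis(silyloxy)dienes. No strong base is present, and the aryl dioxolane has no α-hydrogen through which reversible silyl activation could drain it. This detour makes no new compound (F0).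

3. Step 7. Base-induced self-condensation or cyclization of the bromo keto ester may outpace SN2 attack by the doubly ortho-substituted phenoxide. The fallback sets out from phenol 6 and returns at keto ester 10. Phenol 6 is alkylated with methyl bromoacetate (K2CO3, DMF, rt), an unhindered electrophile without an acidic 1,3-dicarbonyl, to give methyl 2-(Ar-oxy)acetate F2. Crossed Claisen condensation of F2 with the lithium enolate of methyl propanoate (3 equiv, from LiN(iPr)2, THF, −78 °C) should then give 10. The unhindered aryloxyacetate ester is attacked in preference to the twisted, di-ortho-substituted ring A ester.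

Further compounds
F1 | step 10 | methyl 3-(Ar-oxy)-6-methoxy-5-methyl-2-methylidene-4,6-bis(trimethylsilyloxy)cyclohex-4-ene-1-carboxylate | COC(=O)C1C(=C)C(Oc2c(C3OCCO3)c(OCC=C)c(Cl)c(C)c2C(=O)OCC=C)C(O[Si](C)(C)C)=C(C)C1(OC)O[Si](C)(C)C
F0 | step 9 | none | none
F2 | step 7 | methyl 2-(Ar-oxy)acetate | COC(=O)COc1c(C2OCCO2)c(OCC=C)c(Cl)c(C)c1C(=O)OCC=C
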